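**Strategy.** Everything rests on closing the ten-membered ring last, at C3–C4. The step exploits the 2-methylallyl unit C4–C5(C16)=C6 that lies inside that ring next to oxygenated C2: a C2 β-keto sulfone, carried on the carvone-derived ring A, attacks the C4 terminus of a palladium π-allyl complex formed from a C4 carbonate, which forms the C3–C4 bond, the ring and the Z C5=C6 alkene in one operation. The precursor is open-chain between C3 and C4: ring A bears the keto sulfone and, through C9, the C7/C8 acetonide, a C19 Weinreb amide (no allylic C7 lactone) and the allylic carbonate; C14 is a silyl ether so that the C2 ketone can later be reduced under hydroxyl direction.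

Key step: step 33

Remark on numbering: briarane numbering is used throughout (C1 quaternary ring-fusion carbon, C2–C9 round the ten-membered ring, C10 ring-fusion CH, C11–C14 completing ring A, C15 methyl on C1, C16 methyl on C5, C17/C18 the CH–CH3 of the lactone, C19 the lactone carbonyl, C20 methyl on C11); β is the face of ring A that carries C15, α the opposite face.

Assumption: the zinc/ProPhenol alkynylation of step 15 is taken to follow its usual sense, the (R,R)-ligand giving the 7S carbinol; should the sense be opposite for this enal, the enantiomeric ligand is used.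

**Ring A (steps 1–11)**

Step 1
Reactants: 1 (S)-(+)-carvone
Product: 2 6-[(4-methoxybenzyloxy)methyl]carvone (epimers at C6, the future C1)
Conditions: LiN(iPr)2, THF, −78 °C; 4-MeOC6H4CH2OCH2Cl, −78 to −20 °C
Reagents that add atoms: 4-methoxybenzyl chloromethyl ether, COc1ccc(COCCl)cc1
Why: Kinetic α′-deprotonation of the enone and C-alkylation of the lithium enolate by the chloromethyl ether (enolate alkoxymethylation) bring in C2 at the alcohol oxidation level; the new centre is uncontrolled and is planarised again in step 2.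

Step 2
Reactants: 2 6-[(4-methoxybenzyloxy)methyl]carvone
Product: 3 6-methyl-6-[(4-methoxybenzyloxy)methyl]carvone, methyl trans to isopropenyl
Conditions: LiN(iPr)2, THF, −78 °C; MeI, DMPU, −78 to −40 °C
Reagents that add atoms: iodomethane, CI
Why: Enolate alkylation under 1,2-induction: the tetrasubstituted α′ enolate should be methylated anti to the neighbouring isopropenyl group, setting C1 with C15 β and the C2 arm α, cis to the C14 substituent.

Step 3
Reactants: 3 6-methyl-6-[(4-methoxybenzyloxy)methyl]carvone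
Product: 5 C12 β-hydroxy ketone (C10 ketone, C11 epimers), via C12 pinacolboronate 4 (not isolated)
Conditions: B2pin2, CuCl (5 mol%), Xantphos (4,5-bis(diphenylphosphino)-9,9-dimethylxanthene), NaOtBu (10 mol%), MeOH, THF, rt; then 30% H2O2, pH 7 buffer, 0 °C
Reagents that add atoms: hydrogen peroxide, OO
Why: Copper-catalysed conjugate borylation should add boron to C12 anti to the C14 isopropenyl group, as nucleophiles add to carvone, and the C–B bond is oxidised with retention to the C12 β-alcohol; the C11 centre is lost again in step 5.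

Step 4
Reactants: 5 C12 β-hydroxy ketone
Product: 6 C12 triisopropylsilyl ether
Conditions: iPr3SiOTf, 2,6-lutidine, CH2Cl2, −78 to 0 °C
Reagents that add atoms: triisopropylsilyl trifluoromethanesulfonate, CC(C)[Si](OS(=O)(=O)C(F)(F)F)(C(C)C)C(C)C
Why: Silylation of the secondary alcohol with a silyl triflate and a hindered base; the bulky β silyl ether later shields the β face of ring A.

Step 5
Reactants: 6 C12 triisopropylsilyl ether
Product: 7 C10 enol triflate (C10=C11) with C14 isopropenyl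
Conditions: KN(SiMe3)2, THF, −78 °C; PhNTf2, −78 to 0 °C
Reagents that add atoms: N-phenylbis(trifluoromethanesulfonimide), O=S(=O)(N(c1ccccc1)S(=O)(=O)C(F)(F)F)C(F)(F)F
Why: Only the C11 side of the ketone can enolise (C1 is quaternary), so enolate O-triflation gives the tetrasubstituted C10=C11 enol triflate.

Step 6
Reactants: 7 C10 enol triflate with C14 isopropenyl
Product: 9 C14 α-acetate enol triflate, via C14 methoxy hydroperoxide 8 (not isolated)
Conditions: O3, CH2Cl2/MeOH, −78 °C; then Ac2O, Et3N, DMAP (4-dimethylaminopyridine), CH2Cl2, 0 to 40 °C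
Reagents that add atoms: ozone, [O-][O+]=O; methanol, CO
Why: Ozone should cleave the electron-rich 1,1-disubstituted alkene in preference to the triflate-deactivated tetrasubstituted one, and the acetylated methoxy hydroperoxide undergoes Criegee rearrangement in which C14 migrates to oxygen with retention, giving the C14 α-acetate.

Step 7
Reactants: 9 C14 α-acetate enol triflate
Product: 10 methyl C9 enoate (ester on C10=C11), C14 α-acetate
Conditions: Pd(OAc)2 (10 mol%), dppf (1,1′-bis(diphenylphosphino)ferrocene), CO (1 atm), MeOH, Et3N, DMF, 60 °C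
Reagents that add atoms: carbon monoxide, [C-]#[O+]; methanol, CO
Why: Palladium-catalysed alkoxycarbonylation (oxidative addition of the enol triflate, CO insertion, methanolysis) places C9 on C10; no alkene is left that could insert into the acylpalladium intermediate.

Step 8
Reactants: 10 methyl C9 enoate, C14 α-acetate
Product: 11 allylic diol (C9 hydroxymethyl on C10=C11, C14 α-hydroxyl)
Conditions: iBu2AlH, CH2Cl2, −78 to 0 °C
Reagents that add atoms: none
Why: Hydride 1,2-reduction of the enoate to the allylic alcohol and reductive cleavage of the acetate, which frees the C14 hydroxyl that directs step 9.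

Step 9
Reactants: 11 allylic diol
Product: 12 saturated ring-A diol (C9 hydroxymethyl and C20 methyl β, H-10 and H-11 α)
Conditions: [Ir(cod)(PCy3)(py)]PF6 (10 mol%), H2 (1 atm), CH2Cl2, 0 °C to rt
Reagents that add atoms: none
Why: Hydroxyl-directed hydrogenation: the cationic iridium catalyst bound to the homoallylic α C14 hydroxyl (and the C9 hydroxyl) should deliver both hydrogens to the α face, which is also the face opposite the β C12 silyl ether, setting C10 and C11 together.

Step 10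
Reactants: 12 saturated ring-A diol
Product: 13 ring-A hydroxy aldehyde (C9 aldehyde, C14 α-hydroxyl)
Conditions: TEMPO (2,2,6,6-tetramethylpiperidin-1-oxyl, 10 mol%), PhI(OAc)2, CH2Cl2, rt
Reagents that add atoms: none
Why: Nitroxyl-catalysed oxidation is selective for the primary alcohol over the hindered secondary one and is non-basic, so C10 should not epimerise; the trans-disposed C14 hydroxyl cannot form a lactol.

Step 11
Reactants: 13 ring-A hydroxy aldehyde
Product: 14 ring-A aldehyde (C2 O-PMB, C12 β-O-TIPS, C14 α-O-TBS, C9 aldehyde)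
Conditions: tBuMe2SiOTf, 2,6-lutidine, CH2Cl2, −78 °C
Reagents that add atoms: tert-butyldimethylsilyl trifluoromethanesulfonate, CC(C)(C)[Si](C)(C)OS(=O)(=O)C(F)(F)F
Why: Low-temperature silylation of the secondary alcohol with a silyl triflate and a hindered pyridine base leaves the α-branched aldehyde untouched.

**Side-chain fragment (steps 12–18)**

Step 12
Reactants: 15 propargyl alcohol
Product: 16 (Z)-3-iodo-2-methylprop-2-en-1-ol
Conditions: MeMgBr, CuI (10 mol%), THF, 0 °C to rt; I2, −78 to 0 °C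
Reagents that add atoms: methylmagnesium bromide, C[Mg]Br; iodine, II
Why: Copper-catalysed anti-carbomagnesiation of the propargylic alkoxide puts methyl on the internal carbon and the alkoxide-chelated magnesium on the terminus, and iodinolysis with retention gives the Z vinyl iodide.

Step 13
Reactants: 16 (Z)-3-iodo-2-methylprop-2-en-1-ol
Product: 17 (Z)-1-iodo-3-(4-methoxybenzyloxy)-2-methylprop-1-ene
Conditions: NaH, 4-MeOC6H4CH2Cl, Bu4NI (cat.), THF, 0 °C to rt
Reagents that add atoms: 4-methoxybenzyl chloride, COc1ccc(CCl)cc1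
Why: Williamson etherification of the primary alkoxide; the vinyl iodide has no β-hydrogen that could be eliminated.

Step 14
Reactants: 17 (Z)-1-iodo-3-(4-methoxybenzyloxy)-2-methylprop-1-ene
Product: 18 (Z)-4-(4-methoxybenzyloxy)-3-methylbut-2-enal
Conditions: tBuLi, Et2O, −78 °C; DMF; aq NH4Cl
Reagents that add atoms: N,N-dimethylformamide, CN(C)C=O
Why: Iodine–lithium exchange proceeds with retention of alkene geometry and the vinyllithium is formylated by DMF (Bouveault formylation), giving the C4–C7 enal with the Z C5=C6 bond.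

Step 15
Reactants: 18 (Z)-4-(4-methoxybenzyloxy)-3-methylbut-2-enal; 19 propargyl acetate
Product: 20 (4S,5Z)-4-hydroxy-7-(4-methoxybenzyloxy)-6-methylhept-5-en-2-yn-1-yl acetate (C7 carbinol)
Conditions: Me2Zn, (R,R)-ProPhenol (2,6-bis{[(R)-2-(hydroxydiphenylmethyl)pyrrolidin-1-yl]methyl}-4-methylphenol, 20 mol%), Ph3PO, toluene, 0 °C
Reagents that add atoms: none
Why: Catalytic asymmetric alkynylation: the dinuclear zinc–ProPhenol complex binds the zinc acetylide and the enal and should add the alkyne to one aldehyde face, setting C7 (S).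

Step 16
Reactants: 20 C7 carbinol
Product: 21 C7 triethylsilyl ether of 20
Conditions: Et3SiCl, imidazole, CH2Cl2, 0 °C
Reagents that add atoms: chlorotriethylsilane, CC[Si](Cl)(CC)CC
Why: Standard silylation of the secondary propargylic alcohol.

Step 17
Reactants: 21 C7 triethylsilyl ether
Product: 22 (2Z,4S,5Z)-3-iodo-7-(4-methoxybenzyloxy)-6-methyl-4-(triethylsilyloxy)hepta-2,5-dien-1-ol
Conditions: NaAlH2(OCH2CH2OMe)2, THF, 0 °C; EtOAc; then I2, −78 °C
Reagents that add atoms: iodine, II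
Why: The aluminium hydride first cleaves the acetate; the propargylic alkoxide then directs trans-hydroalumination (hydride to C17, aluminium to C8), and iodinolysis with retention gives the vinyl iodide with iodine cis to C19.

Step 18
Reactants: 22 iodo dienol
Product: 23 side-chain vinyl iodide (C19 acetate of 22)
Conditions: Ac2O, pyridine, DMAP (cat.), CH2Cl2, 0 °C
Reagents that add atoms: acetic anhydride, CC(=O)OC(C)=O
Why: Acetylation of the primary allylic alcohol protects C19 through the coupling and the C9 oxidation.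

**Coupling and elaboration to the precursor (steps 19–32)**

Step 19
Reactants: 14 ring-A aldehyde; 23 side-chain vinyl iodide
Product: 24 coupled C9 carbinols (C9 epimers)
Conditions: CrCl2, NiCl2 (1 mol%), DMSO, rt
Reagents that add atoms: none
Why: Nozaki–Hiyama–Kishi coupling: nickel-catalysed formation of the vinylchromium species and its non-basic, chemoselective 1,2-addition to the hindered aldehyde form C8–C9 with retention of alkene geometry; the C9 configuration is reset in steps 20 and 21.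

Step 20
Reactants: 24 coupled C9 carbinols
Product: 25 C9 enone
Conditions: Dess–Martin periodinane, NaHCO3, CH2Cl2, rt
Reagents that add atoms: none
Why: Buffered hypervalent-iodine oxidation of the only free hydroxyl converges both C9 epimers on one enone without touching C10.

Step 21
Reactants: 25 C9 enone
Product: 27 (9S) Z-ene-1,4-diol (C9 and C19 hydroxyls), via (9S) alcohol C19 acetate 26 (not isolated)
Conditions: NaBH4, CeCl3·7H2O, MeOH, −78 °C; then K2CO3, 0 °C
Reagents that add atoms: none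
Why: Luche 1,2-reduction under Felkin–Anh control by C10 (hydride anti to the quaternary C1 branch) should give the 9S alcohol, the epimer that carbon addition to the aldehyde does not favour; carbonate in the same pot methanolyses the primary acetate.

Step 22
Reactants: 27 Z-ene-1,4-diol
Product: 28 butenolide (C19 carbonyl lactonised onto O9, C8=C17)
Conditions: TEMPO (20 mol%), PhI(OAc)2, CH2Cl2, rt
Reagents that add atoms: none
Why: Oxidative lactonisation: the primary allylic alcohol is oxidised first, the Z hydroxy enal closes to the lactol with the cis C9 hydroxyl, and the lactol is oxidised to the lactone.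

Step 23
Reactants: 28 butenolide
Product: 29 C8,C17-epoxy lactone (epoxide oxygen anti to C10)
Conditions: tBuOOH, nBuLi, THF, −78 to −20 °C
Reagents that add atoms: tert-butyl hydroperoxide, CC(C)(C)OO
Why: Nucleophilic (Weitz–Scheffer) epoxidation: the peroxide anion adds to C8 on the lactone face anti to the ring-A substituent of the adjacent C9 and the enolate closes the epoxide, setting C8.

Step 24
Reactants: 29 epoxy lactone
Product: 30 C8-hydroxy C17-methyl lactone
Conditions: Me2CuLi (from MeLi and CuI), Et2O, −40 to 0 °C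
Reagents that add atoms: lithium dimethylcuprate, [Li+].C[Cu-]C
Why: SN2 opening of the α,β-epoxy lactone by the cuprate at the α carbon C17 (C8 is fully substituted) with inversion sets the C17 methyl and leaves the tertiary C8 alcohol.

Step 25
Reactants: 30 C8-hydroxy C17-methyl lactone
Product: 32 C7/C8 acetonide of the lactone, via C7,C8-diol lactone 31 (not isolated)
Conditions: camphor-10-sulfonic acid (cat.), MeOH/CH2Cl2, 0 °C; then Me2C(OMe)2, acetone, rt
Reagents that add atoms: 2,2-dimethoxypropane, COC(C)(C)OC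
Why: Mild acidic methanolysis removes the triethylsilyl ether but not the bulkier silyl ethers, and transketalisation ties the C7/C8 diol as the dioxolane while C19 is still locked in the O9 lactone and cannot lactonise onto O7.

Step 26
Reactants: 32 acetonide lactone
Product: 33 C19 N-methoxy-N-methylamide with free C9 hydroxyl
Conditions: MeNH(OMe)·HCl, iPrMgCl, THF, −20 to 0 °C
Reagents that add atoms: N,O-dimethylhydroxylamine hydrochloride, CNOC.Cl
Why: Aminolysis of the γ-lactone by the magnesium amide gives the open-chain Weinreb amide, which unlike an ester does not re-close onto the C9 hydroxyl.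

Step 27
Reactants: 33 hydroxy Weinreb amide
Product: 34 C9 acetate
Conditions: Ac2O, DMAP, pyridine, CH2Cl2, rt
Reagents that add atoms: acetic anhydride, CC(=O)OC(C)=O
Why: DMAP-catalysed acetylation of the only free hydroxyl installs the C9 acetate of the target.

Step 28
Reactants: 34 C9 acetate
Product: 35 C2,C4-diol
Conditions: DDQ, CH2Cl2/pH 7 buffer, 0 °C to rt
Reagents that add atoms: none
Why: Oxidative cleavage of both 4-methoxybenzyl ethers (benzylic hydride abstraction, hydrolysis of the oxocarbenium ion) leaves silyl ethers, acetonide, acetate and alkene intact.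

Step 29
Reactants: 35 C2,C4-diol
Product: 36 C4 methyl carbonate with free C2 hydroxyl
Conditions: ClCO2Me (1.1 equiv), pyridine, CH2Cl2, −40 to −20 °C
Reagents that add atoms: methyl chloroformate, COC(Cl)=O
Why: The unhindered primary allylic C4 alcohol should be acylated much faster than the neopentyl C2 alcohol beside quaternary C1.

Step 30
Reactants: 36 C4 methyl carbonate
Product: 37 C2 aldehyde
Conditions: Dess–Martin periodinane, NaHCO3, CH2Cl2, rt
Reagents that add atoms: none
Why: Mild oxidation of the remaining primary alcohol gives a non-enolisable neopentyl aldehyde.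

Step 31
Reactants: 37 C2 aldehyde; 38 methyl phenyl sulfone
Product: 39 C2-hydroxy C3-sulfone (C2 epimers)
Conditions: 38, nBuLi, THF, −78 °C; then 37, −78 °C; AcOH quench at −78 °C
Reagents that add atoms: none
Why: 1,2-Addition of the lithiated sulfone to the aldehyde at −78 °C is far faster than attack on the acetate, carbonate or hindered amide and brings in C3 without an acylation step; the C2 configuration is irrelevant.

Step 32
Reactants: 39 C2-hydroxy C3-sulfone
Product: 40 C2 keto sulfone with C4 allylic methyl carbonate (cyclisation precursor)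
Conditions: Dess–Martin periodinane, NaHCO3, CH2Cl2, rt
Reagents that add atoms: none
Why: Oxidation of the β-hydroxy sulfone gives the β-keto sulfone whose C3 methylene is acidic enough for base-free allylic alkylation.

**Key step and completion (steps 33–38)**

Step 33
Reactants: 40 C2 keto sulfone with C4 allylic methyl carbonate
Product: 41 ten-membered C2 ketone C3 sulfone (C3–C4 closed, Z C5=C6)
Conditions: Pd(PPh3)4 (15 mol%), THF, 65 °C, 1 mM, slow addition
Reagents that add atoms: none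
Why: Zerovalent palladium ionises the allylic carbonate with loss of CO2 to a cationic π-allyl complex of divalent palladium spanning C4–C5–C6, and the methoxide released deprotonates the β-keto sulfone, so no external base is needed. The closest known reaction type is the palladium-catalysed intramolecular allylic alkylation (Tsuji–Trost macrocyclisation) of sulfone-stabilised carbanions with allylic carbonates. The ten-membered ring closes by attack of C3 on the unsubstituted C4 terminus, anti to palladium; attack at the hindered C6 terminus would give the eight-membered ring and is disfavoured. The only new stereocentre, C3, is set under thermodynamic control of the acidic keto sulfone and is erased in step 34. The selectivity needed is C4 over C6 and Z over E: the Z carbonate ionises directly to the anti π-allyl isomer, which the C16 methyl on the central carbon C5 stabilises relative to the syn isomer, and the C7/C8 dioxolane holds C6 and C9 cis so that the two reacting ends are preorganised. High dilution suppresses oligomerisation, and neither the ketal oxygen at allylic C7 nor the open-chain amide offers a second ionisable leaving group.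

Step 34
Reactants: 41 ten-membered C2 ketone C3 sulfone
Product: 42 ten-membered C2 ketone
Conditions: SmI2, THF/MeOH, −78 °C
Reagents that add atoms: none
Why: Single-electron reduction of the β-keto sulfone cleaves the C3–S bond through the samarium enolate, which methanol protonates; this is much faster than any reaction of the amide or acetate.

Step 35
Reactants: 42 ten-membered C2 ketone
Product: 43 C14 alcohol (β-hydroxy ketone)
Conditions: HF·pyridine, pyridine, THF, 0 °C to rt
Reagents that add atoms: none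
Why: Buffered fluoride should cleave the tert-butyldimethylsilyl ether at C14 while the bulkier triisopropylsilyl ether at C12 and the acetonide persist.

Step 36
Reactants: 43 C14 alcohol
Product: 44 (2S)-C2,C14-diol
Conditions: Me4NBH(OAc)3, MeCN/AcOH, −30 °C
Reagents that add atoms: none
Why: Evans–Saksena reduction: the C14 hydroxyl exchanges onto boron and delivers hydride intramolecularly through a chair transition state with C3 equatorial, giving the 1,3-anti diol, which is the 2S carbinol of the target.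

Step 37
Reactants: 44 (2S)-C2,C14-diol
Product: 45 C2,C9,C14-triacetate (C12 O-TIPS, C7/C8 acetonide, C19 Weinreb amide)
Conditions: Ac2O, DMAP, pyridine, 40 °C
Reagents that add atoms: acetic anhydride, CC(=O)OC(C)=O
Why: DMAP-catalysed acetylation of the two free secondary hydroxyls; C12 and C8 are still masked.

Step 38
Reactants: 45 triacetate
Product: 47 CNP0195208.2, via C7,C8,C12-triol amide 46 (not isolated)
Conditions: 48% aq HF, MeCN, 0 °C to rt
Reagents that add atoms: none
Why: Aqueous HF removes the triisopropylsilyl ether and hydrolyses the acetonide, and the liberated C7 hydroxyl attacks the protonated Weinreb amide (acyl substitution, five-membered ring closure) to form the γ-lactone, the tertiary C8 hydroxyl staying free.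

**Compound list**

1 | (S)-(+)-carvone | CC(=C)[C@H]1CC=C(C)C(=O)C1 | starting material
2 | 6-[(4-methoxybenzyloxy)methyl]carvone, C6 epimers | COc1ccc(COCC2[C@@H](C(C)=C)CC=C(C)C2=O)cc1 | intermediate
3 | 6-methyl-6-[(4-methoxybenzyloxy)methyl]carvone, methyl trans to isopropenyl (C1, C14 set) | COc1ccc(COC[C@@]2(C)[C@@H](C(C)=C)CC=C(C)C2=O)cc1 | intermediate
4 | C12 β-pinacolboronate of the C10 ketone (C11 epimers) | COc1ccc(COC[C@@]2(C)[C@@H](C(C)=C)C[C@H](B3OC(C)(C)C(C)(C)O3)C(C)C2=O)cc1 | intermediate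
5 | C12 β-hydroxy C10 ketone (C11 epimers) | COc1ccc(COC[C@@]2(C)[C@@H](C(C)=C)C[C@H](O)C(C)C2=O)cc1 | intermediate
6 | C12 β-triisopropylsilyl ether of 5 | COc1ccc(COC[C@@]2(C)[C@@H](C(C)=C)C[C@H](O[Si](C(C)C)(C(C)C)C(C)C)C(C)C2=O)cc1 | intermediate
7 | C10 enol triflate (C10=C11), C14 α-isopropenyl | COc1ccc(COC[C@@]2(C)[C@@H](C(C)=C)C[C@H](O[Si](C(C)C)(C(C)C)C(C)C)C(C)=C2OS(=O)(=O)C(F)(F)F)cc1 | intermediate
8 | C14 (2-methoxy-2-hydroperoxyprop-2-yl) enol triflate | COc1ccc(COC[C@@]2(C)[C@@H](C(C)(OC)OO)C[C@H](O[Si](C(C)C)(C(C)C)C(C)C)C(C)=C2OS(=O)(=O)C(F)(F)F)cc1 | intermediate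
9 | C14 α-acetate enol triflate | COc1ccc(COC[C@@]2(C)[C@@H](OC(C)=O)C[C@H](O[Si](C(C)C)(C(C)C)C(C)C)C(C)=C2OS(=O)(=O)C(F)(F)F)cc1 | intermediate
10 | methyl C9 enoate (C10=C11), C14 α-acetate | COc1ccc(COC[C@@]2(C)[C@@H](OC(C)=O)C[C@H](O[Si](C(C)C)(C(C)C)C(C)C)C(C)=C2C(=O)OC)cc1 | intermediate
11 | allylic diol (C9 hydroxymethyl on C10=C11, C14 α-OH) | COc1ccc(COC[C@@]2(C)[C@@H](O)C[C@H](O[Si](C(C)C)(C(C)C)C(C)C)C(C)=C2CO)cc1 | intermediate
12 | saturated ring-A diol (C9, C20 β; H-10, H-11 α) | COc1ccc(COC[C@@]2(C)[C@@H](O)C[C@H](O[Si](C(C)C)(C(C)C)C(C)C)[C@H](C)[C@@H]2CO)cc1 | intermediate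
13 | ring-A hydroxy aldehyde (C9 aldehyde, C14 α-OH) | COc1ccc(COC[C@@]2(C)[C@@H](O)C[C@H](O[Si](C(C)C)(C(C)C)C(C)C)[C@H](C)[C@@H]2C=O)cc1 | intermediate
14 | ring-A aldehyde (C2 O-PMB, C12 O-TIPS, C14 O-TBS) | COc1ccc(COC[C@@]2(C)[C@@H](O[Si](C)(C)C(C)(C)C)C[C@H](O[Si](C(C)C)(C(C)C)C(C)C)[C@H](C)[C@@H]2C=O)cc1 | intermediate
15 | propargyl alcohol | C#CCO | starting material
16 | (Z)-3-iodo-2-methylprop-2-en-1-ol | OC/C(C)=C\I | intermediate
17 | (Z)-1-iodo-3-(4-methoxybenzyloxy)-2-methylprop-1-ene | COc1ccc(COC/C(C)=C\I)cc1 | intermediate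
18 | (Z)-4-(4-methoxybenzyloxy)-3-methylbut-2-enal | COc1ccc(COC/C(C)=C\C=O)cc1 | intermediate
19 | propargyl acetate | C#CCOC(C)=O | starting material
20 | (4S,5Z)-4-hydroxy-7-(4-methoxybenzyloxy)-6-methylhept-5-en-2-yn-1-yl acetate | COc1ccc(COC/C(C)=C\[C@H](O)C#CCOC(C)=O)cc1 | intermediate
21 | C7 triethylsilyl ether of 20 | COc1ccc(COC/C(C)=C\[C@H](O[Si](CC)(CC)CC)C#CCOC(C)=O)cc1 | intermediate
22 | (2Z,4S,5Z)-3-iodo-7-(4-methoxybenzyloxy)-6-methyl-4-(triethylsilyloxy)hepta-2,5-dien-1-ol | COc1ccc(COC/C(C)=C\[C@H](O[Si](CC)(CC)CC)/C(I)=C/CO)cc1 | intermediate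
23 | side-chain vinyl iodide (C19 acetate of 22) | COc1ccc(COC/C(C)=C\[C@H](O[Si](CC)(CC)CC)/C(I)=C/COC(C)=O)cc1 | intermediate
24 | coupled C9 carbinols (C9 epimers; C8=C17 with C19 acetate cis to C9; C7 O-TES; Z C5=C6) | COc1ccc(COC[C@@]2(C)[C@@H](O[Si](C)(C)C(C)(C)C)C[C@H](O[Si](C(C)C)(C(C)C)C(C)C)[C@H](C)[C@@H]2C(O)/C(=C\COC(C)=O)[C@@H](O[Si](CC)(CC)CC)/C=C(C)\COCc2ccc(OC)cc2)cc1 | intermediate
25 | C9 enone | COc1ccc(COC[C@@]2(C)[C@@H](O[Si](C)(C)C(C)(C)C)C[C@H](O[Si](C(C)C)(C(C)C)C(C)C)[C@H](C)[C@@H]2C(=O)/C(=C\COC(C)=O)[C@@H](O[Si](CC)(CC)CC)/C=C(C)\COCc2ccc(OC)cc2)cc1 | intermediate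
26 | (9S) allylic alcohol, C19 acetate | COc1ccc(COC[C@@]2(C)[C@@H](O[Si](C)(C)C(C)(C)C)C[C@H](O[Si](C(C)C)(C(C)C)C(C)C)[C@H](C)[C@@H]2[C@H](O)/C(=C\COC(C)=O)[C@@H](O[Si](CC)(CC)CC)/C=C(C)\COCc2ccc(OC)cc2)cc1 | intermediate
27 | (9S) Z-ene-1,4-diol (C9 OH, C19 OH) | COc1ccc(COC[C@@]2(C)[C@@H](O[Si](C)(C)C(C)(C)C)C[C@H](O[Si](C(C)C)(C(C)C)C(C)C)[C@H](C)[C@@H]2[C@H](O)/C(=C\CO)[C@@H](O[Si](CC)(CC)CC)/C=C(C)\COCc2ccc(OC)cc2)cc1 | intermediate
28 | butenolide (O9–C19 lactone, C8=C17) | COc1ccc(COC[C@@]2(C)[C@@H](O[Si](C)(C)C(C)(C)C)C[C@H](O[Si](C(C)C)(C(C)C)C(C)C)[C@H](C)[C@@H]2[C@@H]3OC(=O)C=C3[C@@H](O[Si](CC)(CC)CC)/C=C(C)\COCc2ccc(OC)cc2)cc1 | intermediate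
29 | C8,C17-epoxy lactone (epoxide anti to C10) | COc1ccc(COC[C@@]2(C)[C@@H](O[Si](C)(C)C(C)(C)C)C[C@H](O[Si](C(C)C)(C(C)C)C(C)C)[C@H](C)[C@@H]2[C@@H]3OC(=O)[C@H]4O[C@@]34[C@@H](O[Si](CC)(CC)CC)/C=C(C)\COCc2ccc(OC)cc2)cc1 | intermediate
30 | C8-hydroxy C17-methyl lactone (C8, C17 as in the target) | COc1ccc(COC[C@@]2(C)[C@@H](O[Si](C)(C)C(C)(C)C)C[C@H](O[Si](C(C)C)(C(C)C)C(C)C)[C@H](C)[C@@H]2[C@@H]3OC(=O)[C@H](C)[C@]3(O)[C@@H](O[Si](CC)(CC)CC)/C=C(C)\COCc2ccc(OC)cc2)cc1 | intermediate
31 | C7,C8-diol lactone | COc1ccc(COC[C@@]2(C)[C@@H](O[Si](C)(C)C(C)(C)C)C[C@H](O[Si](C(C)C)(C(C)C)C(C)C)[C@H](C)[C@@H]2[C@@H]3OC(=O)[C@H](C)[C@]3(O)[C@@H](O)/C=C(C)\COCc2ccc(OC)cc2)cc1 | intermediate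
32 | C7/C8 acetonide of the O9–C19 lactone | COc1ccc(COC[C@@]2(C)[C@@H](O[Si](C)(C)C(C)(C)C)C[C@H](O[Si](C(C)C)(C(C)C)C(C)C)[C@H](C)[C@@H]2[C@@H]3OC(=O)[C@H](C)[C@@]34OC(C)(C)O[C@H]4/C=C(C)\COCc2ccc(OC)cc2)cc1 | intermediate
33 | C19 Weinreb amide, free C9 OH, C7/C8 acetonide | COc1ccc(COC[C@@]2(C)[C@@H](O[Si](C)(C)C(C)(C)C)C[C@H](O[Si](C(C)C)(C(C)C)C(C)C)[C@H](C)[C@@H]2[C@H](O)[C@]3(OC(C)(C)O[C@H]3/C=C(C)\COCc3ccc(OC)cc3)[C@@H](C)C(=O)N(C)OC)cc1 | intermediate
34 | C9 acetate | COc1ccc(COC[C@@]2(C)[C@@H](O[Si](C)(C)C(C)(C)C)C[C@H](O[Si](C(C)C)(C(C)C)C(C)C)[C@H](C)[C@@H]2[C@H](OC(C)=O)[C@]3(OC(C)(C)O[C@H]3/C=C(C)\COCc3ccc(OC)cc3)[C@@H](C)C(=O)N(C)OC)cc1 | intermediate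
35 | C2,C4-diol | OC[C@@]1(C)[C@@H](O[Si](C)(C)C(C)(C)C)C[C@H](O[Si](C(C)C)(C(C)C)C(C)C)[C@H](C)[C@@H]1[C@H](OC(C)=O)[C@]2(OC(C)(C)O[C@H]2/C=C(C)\CO)[C@@H](C)C(=O)N(C)OC | intermediate
36 | C4 methyl carbonate, free C2 OH | OC[C@@]1(C)[C@@H](O[Si](C)(C)C(C)(C)C)C[C@H](O[Si](C(C)C)(C(C)C)C(C)C)[C@H](C)[C@@H]1[C@H](OC(C)=O)[C@]2(OC(C)(C)O[C@H]2/C=C(C)\COC(=O)OC)[C@@H](C)C(=O)N(C)OC | intermediate
37 | C2 aldehyde | O=C[C@@]1(C)[C@@H](O[Si](C)(C)C(C)(C)C)C[C@H](O[Si](C(C)C)(C(C)C)C(C)C)[C@H](C)[C@@H]1[C@H](OC(C)=O)[C@]2(OC(C)(C)O[C@H]2/C=C(C)\COC(=O)OC)[C@@H](C)C(=O)N(C)OC | intermediate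
38 | methyl phenyl sulfone | CS(=O)(=O)c1ccccc1 | starting material
39 | C2-hydroxy C3-sulfone (C2 epimers) | OC(CS(=O)(=O)c1ccccc1)[C@@]2(C)[C@@H](O[Si](C)(C)C(C)(C)C)C[C@H](O[Si](C(C)C)(C(C)C)C(C)C)[C@H](C)[C@@H]2[C@H](OC(C)=O)[C@]3(OC(C)(C)O[C@H]3/C=C(C)\COC(=O)OC)[C@@H](C)C(=O)N(C)OC | intermediate
40 | C2 keto sulfone with C4 allylic methyl carbonate (cyclisation precursor) | O=C(CS(=O)(=O)c1ccccc1)[C@@]2(C)[C@@H](O[Si](C)(C)C(C)(C)C)C[C@H](O[Si](C(C)C)(C(C)C)C(C)C)[C@H](C)[C@@H]2[C@H](OC(C)=O)[C@]3(OC(C)(C)O[C@H]3/C=C(C)\COC(=O)OC)[C@@H](C)C(=O)N(C)OC | intermediate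
41 | ten-membered C2 ketone C3 sulfone (C3 epimer drawn is inconsequential) | O=C1[C@H](S(=O)(=O)c2ccccc2)C/C(C)=C\[C@@H]3OC(C)(C)O[C@]3([C@@H](C)C(=O)N(C)OC)[C@@H](OC(C)=O)[C@H]4[C@@H](C)[C@@H](O[Si](C(C)C)(C(C)C)C(C)C)C[C@H](O[Si](C)(C)C(C)(C)C)[C@@]41C | intermediate
42 | ten-membered C2 ketone | O=C1CC/C(C)=C\[C@@H]2OC(C)(C)O[C@]2([C@@H](C)C(=O)N(C)OC)[C@@H](OC(C)=O)[C@H]2[C@@H](C)[C@@H](O[Si](C(C)C)(C(C)C)C(C)C)C[C@H](O[Si](C)(C)C(C)(C)C)[C@@]21C | intermediate
43 | C14 alcohol of the ten-membered ketone | O=C1CC/C(C)=C\[C@@H]2OC(C)(C)O[C@]2([C@@H](C)C(=O)N(C)OC)[C@@H](OC(C)=O)[C@H]2[C@@H](C)[C@@H](O[Si](C(C)C)(C(C)C)C(C)C)C[C@H](O)[C@@]21C | intermediate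
44 | (2S)-C2,C14-diol | O[C@H]1CC/C(C)=C\[C@@H]2OC(C)(C)O[C@]2([C@@H](C)C(=O)N(C)OC)[C@@H](OC(C)=O)[C@H]2[C@@H](C)[C@@H](O[Si](C(C)C)(C(C)C)C(C)C)C[C@H](O)[C@@]21C | intermediate
45 | C2,C9,C14-triacetate (C12 O-TIPS, C7/C8 acetonide, C19 Weinreb amide) | CC(=O)O[C@H]1CC/C(C)=C\[C@@H]2OC(C)(C)O[C@]2([C@@H](C)C(=O)N(C)OC)[C@@H](OC(C)=O)[C@H]2[C@@H](C)[C@@H](O[Si](C(C)C)(C(C)C)C(C)C)C[C@H](OC(C)=O)[C@@]21C | intermediate
46 | C7,C8,C12-triol C19 Weinreb amide | CC(=O)O[C@H]1CC/C(C)=C\[C@H](O)[C@@](O)([C@@H](C)C(=O)N(C)OC)[C@@H](OC(C)=O)[C@H]2[C@@H](C)[C@@H](O)C[C@H](OC(C)=O)[C@@]21C | intermediate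
47 | CNP0195208.2 | CC(=O)O[C@H]1CC/C(C)=C\[C@@H]2OC(=O)[C@H](C)[C@@]2(O)[C@@H](OC(C)=O)[C@H]2[C@@H](C)[C@@H](O)C[C@H](OC(C)=O)[C@@]21C | target

**Totals.** Total step count: 38. Longest linear sequence: 31 steps (steps 1–11 and 19–38); the side-chain fragment takes 7 steps (12–18).

**Steps most likely to fail**

1. Step 33 (ring closure). Oligomerisation may outrun cyclisation, the enolate may be allylated on oxygen, or the π-allyl complex may lose a β-hydrogen to a diene. Fallback: close the same C3–C4 bond without palladium by SN2 alkylation. It sets out from diol 35: Corey–Kim chlorination (N-chlorosuccinimide, Me2S), selective for the allylic alcohol, would give the C4 allylic chloride F1; Dess–Martin oxidation the C2 aldehyde F2; addition of LiCH2SO2Ph the hydroxy sulfones F3; Dess–Martin oxidation the keto sulfone chloride F4; Cs2CO3 with catalytic NaI in MeCN at high dilution would then alkylate C3 and return to 41.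

2. Step 23 (epoxidation). Peroxide addition to the crowded β,γ-disubstituted butenolide may be slow, so that γ-deprotonation (loss of the C9 configuration) or lactone cleavage competes. Fallback: reagent-controlled epoxidation before lactonisation. It sets out from ene-diol 27: Sharpless epoxidation of the primary allylic alcohol (Ti(OiPr)4, D-(−)-diethyl tartrate, tBuOOH) would give the epoxy diol F5; Me2CuLi would open it at C17 with inversion to the triol F6; TEMPO/PhI(OAc)2 would oxidise the primary alcohol and close the lactone onto the C9 hydroxyl, returning to 30.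

3. Step 19 (fragment coupling). Addition of the vinylchromium species to the doubly hindered aldehyde may be slow, so that protodehalogenation of the vinyl iodide or ionisation of its allylic acetate by nickel takes over. Fallback: a vinyllithium addition with a base-stable C19 group. It sets out from iodo alcohol 22 and aldehyde 14: silylation (Et3SiCl, imidazole) would give the bis(triethylsilyl) ether F7; iodine–lithium exchange (tBuLi, Et2O, −78 °C) and addition to 14 the C9 carbinols F8; Dess–Martin oxidation the enone F9; Luche reduction the 9S alcohol F10, whose primary triethylsilyl ether is then cleaved selectively (pyridinium p-toluenesulfonate, MeOH, 0 °C) to return to 27.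

**Further compounds**

F1 | step 33 | C4 allylic chloride, free C2 hydroxyl | OC[C@@]1(C)[C@@H](O[Si](C)(C)C(C)(C)C)C[C@H](O[Si](C(C)C)(C(C)C)C(C)C)[C@H](C)[C@@H]1[C@H](OC(C)=O)[C@]2(OC(C)(C)O[C@H]2/C=C(C)\CCl)[C@@H](C)C(=O)N(C)OC
F2 | step 33 | C4 allylic chloride, C2 aldehyde | O=C[C@@]1(C)[C@@H](O[Si](C)(C)C(C)(C)C)C[C@H](O[Si](C(C)C)(C(C)C)C(C)C)[C@H](C)[C@@H]1[C@H](OC(C)=O)[C@]2(OC(C)(C)O[C@H]2/C=C(C)\CCl)[C@@H](C)C(=O)N(C)OC
F3 | step 33 | C4 allylic chloride, C2-hydroxy C3-sulfone (C2 epimers) | OC(CS(=O)(=O)c1ccccc1)[C@@]2(C)[C@@H](O[Si](C)(C)C(C)(C)C)C[C@H](O[Si](C(C)C)(C(C)C)C(C)C)[C@H](C)[C@@H]2[C@H](OC(C)=O)[C@]3(OC(C)(C)O[C@H]3/C=C(C)\CCl)[C@@H](C)C(=O)N(C)OC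
F4 | step 33 | C4 allylic chloride, C2 keto sulfone | O=C(CS(=O)(=O)c1ccccc1)[C@@]2(C)[C@@H](O[Si](C)(C)C(C)(C)C)C[C@H](O[Si](C(C)C)(C(C)C)C(C)C)[C@H](C)[C@@H]2[C@H](OC(C)=O)[C@]3(OC(C)(C)O[C@H]3/C=C(C)\CCl)[C@@H](C)C(=O)N(C)OC
F5 | step 23 | C8,C17-epoxy C9,C19-diol | COc1ccc(COC[C@@]2(C)[C@@H](O[Si](C)(C)C(C)(C)C)C[C@H](O[Si](C(C)C)(C(C)C)C(C)C)[C@H](C)[C@@H]2[C@H](O)[C@@]3(O[C@@H]3CO)[C@@H](O[Si](CC)(CC)CC)/C=C(C)\COCc2ccc(OC)cc2)cc1
F6 | step 23 | C8,C9,C19-triol with C17 methyl | COc1ccc(COC[C@@]2(C)[C@@H](O[Si](C)(C)C(C)(C)C)C[C@H](O[Si](C(C)C)(C(C)C)C(C)C)[C@H](C)[C@@H]2[C@H](O)[C@](O)([C@@H](C)CO)[C@@H](O[Si](CC)(CC)CC)/C=C(C)\COCc2ccc(OC)cc2)cc1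
F7 | step 19 | bis(triethylsilyl) ether of iodo alcohol 22 | COc1ccc(COC/C(C)=C\[C@H](O[Si](CC)(CC)CC)/C(I)=C/CO[Si](CC)(CC)CC)cc1
F8 | step 19 | coupled C9 carbinols with C19 O-TES (C9 epimers) | COc1ccc(COC[C@@]2(C)[C@@H](O[Si](C)(C)C(C)(C)C)C[C@H](O[Si](C(C)C)(C(C)C)C(C)C)[C@H](C)[C@@H]2C(O)/C(=C\CO[Si](CC)(CC)CC)[C@@H](O[Si](CC)(CC)CC)/C=C(C)\COCc2ccc(OC)cc2)cc1
F9 | step 19 | C9 enone with C19 O-TES | COc1ccc(COC[C@@]2(C)[C@@H](O[Si](C)(C)C(C)(C)C)C[C@H](O[Si](C(C)C)(C(C)C)C(C)C)[C@H](C)[C@@H]2C(=O)/C(=C\CO[Si](CC)(CC)CC)[C@@H](O[Si](CC)(CC)CC)/C=C(C)\COCc2ccc(OC)cc2)cc1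
F10 | step 19 | (9S) allylic alcohol with C19 O-TES | COc1ccc(COC[C@@]2(C)[C@@H](O[Si](C)(C)C(C)(C)C)C[C@H](O[Si](C(C)C)(C(C)C)C(C)C)[C@H](C)[C@@H]2[C@H](O)/C(=C\CO[Si](CC)(CC)CC)[C@@H](O[Si](CC)(CC)CC)/C=C(C)\COCc2ccc(OC)cc2)cc1
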